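Readings and results are simulated from invented constants; noise was put on by code.

In a one-step world, E → Q with nothing beside it gives a percentage of Q that does not hang on the charge, but ochre reached 81.9% and grey 31.8% at 5.00 min.

| flask | E | remark | time |
|---|---|---|---|
| ochre | 0.030 M | run made earlier |  |
| grey | 0.50 M | run made earlier |  |
| cedar | 0.050 M |  | 5.0 min |
| ash | 0.40 M |  | 5.0 min |
| maple | 0.15 M |  | 5.0 min |
| larch | 0.10 M |  | 5.0 min |
| birch | 0.025 M |  | 5.0 min |

| run | time / min | Q / % |
|---|---|---|
| ochre | 1.00 | 59.8 |
| ochre | 2.00 | 72.6 |
| ochre | 3.00 | 77.7 |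
| ochre | 4.00 | 80.4 |
| ochre | 5.00 | 81.9 |
| grey | 1.00 | 25.0 |
| grey | 2.00 | 29.1 |
| grey | 3.00 | 30.6 |
| grey | 4.00 | 31.8 |
| grey | 5.00 | 31.8 |

(readings scatter by 0.3 percentage points)

- percentages count the E that a species holds: one J or X counts as two
- Q is meant together with its Z and X
- solid, in amounts per volume of the solution: Z
- steps that have been proposed: E + Q <-> X; E <-> D; Z <-> Q; 2 E -> J; E -> Q
- in an amount of Q, one X counts as one Q

- all flasks from highest to lowest amount of Q, in percent of the E charged, at 5.0 min (cedar / ash / maple / larch / birch)
- the amount of Q, in percent of the E charged of the flask you put first, at 5.0 min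
- the amount of Q, in percent of the E charged of the flask you put last, at 5.0 min

So I let a proposed second step compete: two E pairing into J, which goes with [E] squared. Call a the rate at which pairing uses E over the rate at which E → Q uses it, at the start. The share of E ending as Q is then ln(1 + a)/a, and a grows in proportion to the charge. By trial, grey gave a = 6.20, so the pairing strength, a per molar of E charged (a selectivity factor, in the usual term), was 12.4 L mol⁻¹.

That strength was my weak link. Ochre gave a = 0.472 and a strength of 15.7 L mol⁻¹, more than grey's. Grey's strength put birch at 87.1%, ochre's at 84.3%. So for the two end flasks I took the strength of the nearer run: birch 84.3% from ochre, ash 36.0% from grey. Since ln(1 + a)/a falls as a rises, my order ran from the lowest charge to the highest.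

The forecast said birch > cedar > larch > maple > ash, with 84% and 35.8%, on the ground that “Yield should therefore fall steadily with charge”.

The flasks gave birch > cedar > larch > maple > ash, with birch at 84.2% and ash at 36.4%.

    E + Q ⇌ X, settled at all times (K = 21.0 L mol⁻¹)
    E ⇌ D (K = 0.506, k = 0.00593 s⁻¹)
    Z ⇌ Q, rate k3*(cs3 - [Q]) while solid is left; crystals form when [Q] > cs3 (solubility = 22.0 mM, k = 0.599 s⁻¹)
    2 E → J (k = 0.223 L mol⁻¹ s⁻¹)
    E → Q (k = 0.0274 s⁻¹)

In ash, pairing had half of its turnover up to 5.00 min behind it by 0.0516 min, earlier than E → Q at 0.324 min. The rate at which E → Q used E over the rate at which pairing used it rose in ash from 0.15 just after the start to 1.0 at 0.324 min and 50 at 5.00 min. Grey's pairing strength had given ash 36.0%, against 36.4% in the flask. For the neighbour of ash charged with 0.10 M, grey's strength gives 65.0%, and that neighbour stands at 64.0%.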